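**Retrosynthetic overview**
- Last C–C bond: catalytic asymmetric vinylogous Mukaiyama aldol of a labda-8(17),13E-dien-15-al with 4-methyl-2-silyloxyfuran. It installs the butenolide and both side-chain stereocentres in one step.
- Enal ⇐ terminal alkyne (Negishi carboalumination/CH2O) ⇐ 12-chloro-tetranorlabdane core.
- Core ⇐ acyclic (S)-silyloxy epoxy-diene by one Ti(III) radical bicyclization: ring A (C4–C5) forms first, then ring B (C9–C10), ending as the exocyclic alkene. The single C6 carbinol centre controls C4, C5, C9 and C10.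
- Epoxy-diene ⇐ methyl ketone (sulfur ylide) ⇐ terminal alkene (Wacker) ⇐ CBS-reduced enone from NHK union of two carboalumination-derived C7/C8 pieces.

Assumption: 1, 8 and 24 are purchased; labdane numbering (C1–C20) is used in names; the sense of the Ti–BINOL aldol ((R)-BINOL → S,S adduct) is taken by analogy with 2-silyloxyfuran/aldehyde precedent and must be confirmed (Mosher), the ligand antipode being the remedy.

**Step 1**
Reactants: 1 tert-butyl(but-3-yn-1-yloxy)dimethylsilane
Product: 4 (E)-6-[(tert-butyldimethylsilyl)oxy]-4-methylhex-3-en-1-ol, via dimethyl[(E)-4-(tert-butyldimethylsilyloxy)-2-methylbut-1-en-1-yl]alane 2 (not isolated), via lithium butyl(dimethyl)[(E)-4-(tert-butyldimethylsilyloxy)-2-methylbut-1-en-1-yl]aluminate 3 (not isolated)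
Conditions: AlMe3, Cp2ZrCl2 (cat.), CH2Cl2, 0 °C→rt; n-BuLi, THF, −30 °C; ethylene oxide, −30→0 °C; aq. Rochelle salt
Reagents that add atoms: trimethylaluminium C[Al](C)C; ethylene oxide C1CO1
Why: Negishi Zr-catalysed carboalumination adds Me–Al syn across the terminal alkyne (Me to the internal carbon), fixing the E trisubstituted alkene, and the derived alanate opens ethylene oxide with retention of alkene geometry.

**Step 2**
Reactants: 4 (E)-6-[(tert-butyldimethylsilyl)oxy]-4-methylhex-3-en-1-ol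
Product: 5 (E)-tert-butyl[(6-chloro-3-methylhex-3-en-1-yl)oxy]dimethylsilane
Conditions: PPh3, NCS, CH2Cl2, 0 °C→rt
Reagents that add atoms: N-chlorosuccinimide O=C1CCC(=O)N1Cl
Why: Appel-type chlorination proceeds by SN2 displacement of an alkoxyphosphonium under neutral conditions that leave the TBS ether and the alkene untouched.

**Step 3**
Reactants: 5 (E)-tert-butyl[(6-chloro-3-methylhex-3-en-1-yl)oxy]dimethylsilane
Product: 6 (E)-6-chloro-3-methylhex-3-en-1-ol
Conditions: CSA (cat.), MeOH, 0 °C→rt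
Reagents that add atoms: none
Why: Acid-catalysed methanolysis cleaves the unhindered primary TBS ether while the alkyl chloride and trisubstituted alkene are inert.

**Step 4**
Reactants: 6 (E)-6-chloro-3-methylhex-3-en-1-ol
Product: 7 (E)-6-chloro-3-methylhex-3-enal
Conditions: Dess–Martin periodinane, CH2Cl2, 0 °C; used crude
Reagents that add atoms: none
Why: Dess–Martin oxidation is neutral and fast, so the β,γ-unsaturated aldehyde is obtained without migration of the alkene into conjugation.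

**Step 5**
Reactants: 8 hept-1-en-6-yne
Product: 10 (E)-1-iodo-2-methylhepta-1,6-diene, via dimethyl[(E)-2-methylhepta-1,6-dien-1-yl]alane 9 (not isolated)
Conditions: AlMe3, Cp2ZrCl2 (cat.), CH2Cl2, 0 °C→rt; I2, THF, −30→0 °C
Reagents that add atoms: trimethylaluminium C[Al](C)C; iodine II
Why: Negishi carboalumination is selective for the alkyne over the terminal alkene, and iodinolysis of the C–Al bond occurs with retention to give the E vinyl iodide.

**Step 6**
Reactants: 7 (E)-6-chloro-3-methylhex-3-enal; 10 (E)-1-iodo-2-methylhepta-1,6-diene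
Product: 11 rac-(3E,7E)-1-chloro-4,8-dimethyltrideca-3,7,12-trien-6-ol
Conditions: CrCl2 (4 equiv), NiCl2 (1 mol%), DMSO, rt
Reagents that add atoms: none
Why: Nozaki–Hiyama–Kishi coupling inserts Ni/Cr into the vinyl iodide with retention, and the non-basic alkenylchromium adds only to the aldehyde without enolising the β,γ-enal; the carbinol forms racemic and is corrected in steps 7–8.

**Step 7**
Reactants: 11 rac-(3E,7E)-1-chloro-4,8-dimethyltrideca-3,7,12-trien-6-ol
Product: 12 (3E,7E)-1-chloro-4,8-dimethyltrideca-3,7,12-trien-6-one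
Conditions: Dess–Martin periodinane, CH2Cl2, 0 °C
Reagents that add atoms: none
Why: Dess–Martin oxidation gives the enone under neutral conditions that do not move the skipped C3=C4 alkene into conjugation.

**Step 8**
Reactants: 12 (3E,7E)-1-chloro-4,8-dimethyltrideca-3,7,12-trien-6-one
Product: 13 (6S,3E,7E)-1-chloro-4,8-dimethyltrideca-3,7,12-trien-6-ol
Conditions: (R)-Me-CBS (0.2 equiv), catecholborane, toluene, −78 °C
Reagents that add atoms: none
Why: Corey–Bakshi–Shibata reduction with the alkenyl group as the large substituent gives the (S)-allylic alcohol (C6 of the target) from the (R)-oxazaborolidine, and catecholborane at −78 °C does not hydroborate the alkenes.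

**Step 9**
Reactants: 13 (6S,3E,7E)-1-chloro-4,8-dimethyltrideca-3,7,12-trien-6-ol
Product: 14 tert-butyl{[(6S,3E,7E)-1-chloro-4,8-dimethyltrideca-3,7,12-trien-6-yl]oxy}dimethylsilane
Conditions: TBSCl, imidazole, DMF, rt
Reagents that add atoms: tert-butyldimethylsilyl chloride CC(C)(C)[Si](C)(C)Cl
Why: Standard silylation installs the bulky OTBS group that serves as the stereocontrol element in step 12.

**Step 10**
Reactants: 14 tert-butyl{[(6S,3E,7E)-1-chloro-4,8-dimethyltrideca-3,7,12-trien-6-yl]oxy}dimethylsilane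
Product: 15 (8S,6E,10E)-8-[(tert-butyldimethylsilyl)oxy]-13-chloro-6,10-dimethyltrideca-6,10-dien-2-one
Conditions: PdCl2 (10 mol%), CuCl, O2 (1 atm), DMF/H2O, rt
Reagents that add atoms: water O
Why: Tsuji–Wacker oxidation (Markovnikov hydroxypalladation, β-H elimination, O2 as terminal oxidant) is selective for the monosubstituted terminal alkene and leaves the trisubstituted alkenes, allylic silyl ether and chloride alone.

**Step 11**
Reactants: 15 (8S,6E,10E)-8-[(tert-butyldimethylsilyl)oxy]-13-chloro-6,10-dimethyltrideca-6,10-dien-2-one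
Product: 16 tert-butyl{[(6S,3E,7E)-1-chloro-4,8-dimethyl-11-(2-methyloxiran-2-yl)undeca-3,7-dien-6-yl]oxy}dimethylsilane (1:1 at the oxirane carbon)
Conditions: Me3S(O)I, NaH, DMSO/THF, rt
Reagents that add atoms: trimethylsulfoxonium iodide C[S+](C)(C)=O.[I-]
Why: Corey–Chaykovsky epoxidation adds the sulfoxonium ylide to the only carbonyl and closes to the 2,2-disubstituted oxirane; the new centre forms as a mixture, which does not matter because it becomes a planar radical in step 12.

**Step 12**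
Reactants: 16 tert-butyl{[(6S,3E,7E)-1-chloro-4,8-dimethyl-11-(2-methyloxiran-2-yl)undeca-3,7-dien-6-yl]oxy}dimethylsilane
Product: 17 (4R,5R,6S,9S,10R)-6-(tert-butyldimethylsilyloxy)-12-chloro-13,14,15,16-tetranorlabd-8(17)-en-18-ol (trans-decalin; 4α-CH2OH, 4β-CH3, 5α-H, 6α-OTBS, 10β-CH3, 9β-CH2CH2Cl, 8-exo-methylene)
Conditions: Cp2TiCl2 (2.5 equiv), Mn dust, THF (0.01 M, slow addition), rt; then dilute HCl work-up
Reagents that add atoms: none
Why: Proposed new method: Cp2TiCl opens the oxirane homolytically to a planar tertiary β-titanoxy radical (both epimers converge), which adds 6-endo to C5=C10, and the new C10 radical adds 6-endo to C8=C9 through a chair–chair array; the C6–OTBS group sits equatorial (axial would clash with the C10 methyl) and so fixes the absolute sense, the bulky CH2OTi arm takes the equatorial 4α position, the E alkenes give the trans fusion and 9β chain, and Ti(III) trapping of the C8 radical with loss of a C17 hydrogen gives the exocyclic alkene; closest known reaction: Ti(III)-mediated (Nugent–RajanBabu) radical cyclization of 2,3-epoxypolyprenes to exocyclic-alkene terpenoids, extended here to a 1,1-disubstituted epoxide and to 1,2-induction from an allylic silyl ether.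

**Step 13**
Reactants: 17 (4R,5R,6S,9S,10R)-6-(tert-butyldimethylsilyloxy)-12-chloro-13,14,15,16-tetranorlabd-8(17)-en-18-ol
Product: 18 (4R,5R,6S,9S,10R)-6,18-bis(tert-butyldimethylsilyloxy)-12-chloro-13,14,15,16-tetranorlabd-8(17)-ene
Conditions: TBSCl, imidazole, DMF, rt
Reagents that add atoms: tert-butyldimethylsilyl chloride CC(C)(C)[Si](C)(C)Cl
Why: Silylation of the neopentyl primary alcohol protects it from the organometallic and Lewis-acid steps that follow.

**Step 14**
Reactants: 18 (4R,5R,6S,9S,10R)-6,18-bis(tert-butyldimethylsilyloxy)-12-chloro-13,14,15,16-tetranorlabd-8(17)-ene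
Product: 19 (4R,5R,6S,9S,10R)-6,18-bis(tert-butyldimethylsilyloxy)-15,16-dinorlabd-8(17)-en-13-yne
Conditions: LiC≡CH·H2NCH2CH2NH2, NaI (cat.), DMSO, rt→40 °C
Reagents that add atoms: lithium acetylide ethylenediamine complex [Li]C#C.NCCN
Why: SN2 alkynylation of the unhindered primary chloride (in situ Finkelstein) by lithium acetylide; silyl ethers and the exocyclic alkene are inert.

**Step 15**
Reactants: 19 (4R,5R,6S,9S,10R)-6,18-bis(tert-butyldimethylsilyloxy)-15,16-dinorlabd-8(17)-en-13-yne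
Product: 22 (4R,5R,6S,9S,10R,13E)-6,18-bis(tert-butyldimethylsilyloxy)labda-8(17),13-dien-15-ol, via (13E)-14-(dimethylalumanyl)-6,18-bis(tert-butyldimethylsilyloxy)-15-norlabda-8(17),13-diene 20 (not isolated), via its lithium butyl(dimethyl)aluminate 21 (not isolated)
Conditions: AlMe3, Cp2ZrCl2 (0.5 equiv), CH2Cl2, 0 °C→rt; n-BuLi, THF, −78 °C; (CH2O)n, −78 °C→rt
Reagents that add atoms: trimethylaluminium C[Al](C)C; formaldehyde (as paraformaldehyde) C=O
Why: Negishi carboalumination (syn Me–Al addition, Me to C13) followed by formaldehyde trapping of the alanate with retention gives the 13E allylic alcohol; the 1,1-disubstituted exocyclic alkene is not carbometalated under these conditions.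

**Step 16**
Reactants: 22 (4R,5R,6S,9S,10R,13E)-6,18-bis(tert-butyldimethylsilyloxy)labda-8(17),13-dien-15-ol
Product: 23 (4R,5R,6S,9S,10R,13E)-6,18-bis(tert-butyldimethylsilyloxy)labda-8(17),13-dien-15-al
Conditions: MnO2, CH2Cl2, rt
Reagents that add atoms: none
Why: MnO2 oxidises only the allylic alcohol and preserves the E geometry.

**Step 17**
Reactants: 24 4-methylfuran-2(5H)-one
Product: 25 trimethyl[(4-methylfuran-2-yl)oxy]silane
Conditions: TMSOTf, Et3N, CH2Cl2, 0 °C; distil
Reagents that add atoms: trimethylsilyl trifluoromethanesulfonate C[Si](C)(C)OS(=O)(=O)C(F)(F)F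
Why: Soft enolisation at the γ-position of the butenolide gives the aromatic 2-silyloxyfuran.

**Step 18**
Reactants: 23 (4R,5R,6S,9S,10R,13E)-6,18-bis(tert-butyldimethylsilyloxy)labda-8(17),13-dien-15-al; 25 trimethyl[(4-methylfuran-2-yl)oxy]silane
Product: 27 6,18-bis(tert-butyldimethylsilyl) ether of the target (side-chain carbinol S, butenolide C5 S), via its 15-O-trimethylsilyl ether 26 (not isolated)
Conditions: (R)-BINOL (20 mol%), Ti(OiPr)4 (20 mol%), Et2O, −20 °C; then dilute HCl/THF, 0 °C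
Reagents that add atoms: none
Why: In this catalytic asymmetric vinylogous Mukaiyama aldol the BINOL–Ti Lewis acid binds the enal and 25 attacks through its C5 (γ) carbon on one aldehyde face in an open, intrinsically threo-selective transition state, so both new centres are reagent-controlled (the decalin centres are too remote to interfere), and the silyl-transfer product 26 is cleaved on work-up.

**Step 19**
Reactants: 27 6,18-bis(tert-butyldimethylsilyl) ether of the target
Product: 28 CNP0221530.1, (5S)-5-[(1S,2E)-1-hydroxy-5-{(1S,4S,4aR,5R,8aR)-4-hydroxy-5-(hydroxymethyl)-5,8a-dimethyl-2-methylidenedecahydronaphthalen-1-yl}-3-methylpent-2-en-1-yl]-4-methylfuran-2(5H)-one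
Conditions: HF·pyridine, pyridine/THF, 0 °C→rt
Reagents that add atoms: none
Why: Fluoride-mediated desilylation removes both TBS ethers under buffered, non-basic conditions that neither epimerise the butenolide γ-centre nor ionise the allylic alcohol.

**Compound list**
1 | tert-butyl(but-3-yn-1-yloxy)dimethylsilane | C#CCCO[Si](C)(C)C(C)(C)C | starting material
2 | dimethyl[(E)-4-(tert-butyldimethylsilyloxy)-2-methylbut-1-en-1-yl]alane | C[Al](C)/C=C(\C)CCO[Si](C)(C)C(C)(C)C | intermediate
3 | lithium butyl(dimethyl)[(E)-4-(tert-butyldimethylsilyloxy)-2-methylbut-1-en-1-yl]aluminate | [Li+].CCCC[Al-](C)(C)/C=C(\C)CCO[Si](C)(C)C(C)(C)C | intermediate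
4 | (E)-6-[(tert-butyldimethylsilyl)oxy]-4-methylhex-3-en-1-ol | OCC/C=C(\C)CCO[Si](C)(C)C(C)(C)C | intermediate
5 | (E)-tert-butyl[(6-chloro-3-methylhex-3-en-1-yl)oxy]dimethylsilane | ClCC/C=C(\C)CCO[Si](C)(C)C(C)(C)C | intermediate
6 | (E)-6-chloro-3-methylhex-3-en-1-ol | ClCC/C=C(\C)CCO | intermediate
7 | (E)-6-chloro-3-methylhex-3-enal | ClCC/C=C(\C)CC=O | intermediate
8 | hept-1-en-6-yne | C#CCCCC=C | starting material
9 | dimethyl[(E)-2-methylhepta-1,6-dien-1-yl]alane | C[Al](C)/C=C(\C)CCCC=C | intermediate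
10 | (E)-1-iodo-2-methylhepta-1,6-diene | I/C=C(\C)CCCC=C | intermediate
11 | rac-(3E,7E)-1-chloro-4,8-dimethyltrideca-3,7,12-trien-6-ol | ClCC/C=C(\C)CC(O)/C=C(\C)CCCC=C | intermediate
12 | (3E,7E)-1-chloro-4,8-dimethyltrideca-3,7,12-trien-6-one | ClCC/C=C(\C)CC(=O)/C=C(\C)CCCC=C | intermediate
13 | (6S,3E,7E)-1-chloro-4,8-dimethyltrideca-3,7,12-trien-6-ol | ClCC/C=C(\C)C[C@H](O)/C=C(\C)CCCC=C | intermediate
14 | tert-butyl{[(6S,3E,7E)-1-chloro-4,8-dimethyltrideca-3,7,12-trien-6-yl]oxy}dimethylsilane | ClCC/C=C(\C)C[C@H](O[Si](C)(C)C(C)(C)C)/C=C(\C)CCCC=C | intermediate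
15 | (8S,6E,10E)-8-[(tert-butyldimethylsilyl)oxy]-13-chloro-6,10-dimethyltrideca-6,10-dien-2-one | ClCC/C=C(\C)C[C@H](O[Si](C)(C)C(C)(C)C)/C=C(\C)CCCC(C)=O | intermediate
16 | tert-butyl{[(6S,3E,7E)-1-chloro-4,8-dimethyl-11-(2-methyloxiran-2-yl)undeca-3,7-dien-6-yl]oxy}dimethylsilane (both oxirane epimers) | ClCC/C=C(\C)C[C@H](O[Si](C)(C)C(C)(C)C)/C=C(\C)CCCC1(C)CO1 | intermediate
17 | (4R,5R,6S,9S,10R)-6-(tert-butyldimethylsilyloxy)-12-chloro-13,14,15,16-tetranorlabd-8(17)-en-18-ol | C=C1C[C@H](O[Si](C)(C)C(C)(C)C)[C@H]2[C@](C)(CO)CCC[C@]2(C)[C@H]1CCCl | intermediate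
18 | (4R,5R,6S,9S,10R)-6,18-bis(tert-butyldimethylsilyloxy)-12-chloro-13,14,15,16-tetranorlabd-8(17)-ene | C=C1C[C@H](O[Si](C)(C)C(C)(C)C)[C@H]2[C@](C)(CO[Si](C)(C)C(C)(C)C)CCC[C@]2(C)[C@H]1CCCl | intermediate
19 | (4R,5R,6S,9S,10R)-6,18-bis(tert-butyldimethylsilyloxy)-15,16-dinorlabd-8(17)-en-13-yne | C=C1C[C@H](O[Si](C)(C)C(C)(C)C)[C@H]2[C@](C)(CO[Si](C)(C)C(C)(C)C)CCC[C@]2(C)[C@H]1CCC#C | intermediate
20 | (13E)-14-(dimethylalumanyl)-6,18-bis(tert-butyldimethylsilyloxy)-15-norlabda-8(17),13-diene | C=C1C[C@H](O[Si](C)(C)C(C)(C)C)[C@H]2[C@](C)(CO[Si](C)(C)C(C)(C)C)CCC[C@]2(C)[C@H]1CC/C(C)=C/[Al](C)C | intermediate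
21 | lithium butyl(dimethyl)aluminate of 20 | [Li+].C=C1C[C@H](O[Si](C)(C)C(C)(C)C)[C@H]2[C@](C)(CO[Si](C)(C)C(C)(C)C)CCC[C@]2(C)[C@H]1CC/C(C)=C/[Al-](C)(C)CCCC | intermediate
22 | (4R,5R,6S,9S,10R,13E)-6,18-bis(tert-butyldimethylsilyloxy)labda-8(17),13-dien-15-ol | C=C1C[C@H](O[Si](C)(C)C(C)(C)C)[C@H]2[C@](C)(CO[Si](C)(C)C(C)(C)C)CCC[C@]2(C)[C@H]1CC/C(C)=C/CO | intermediate
23 | (4R,5R,6S,9S,10R,13E)-6,18-bis(tert-butyldimethylsilyloxy)labda-8(17),13-dien-15-al | C=C1C[C@H](O[Si](C)(C)C(C)(C)C)[C@H]2[C@](C)(CO[Si](C)(C)C(C)(C)C)CCC[C@]2(C)[C@H]1CC/C(C)=C/C=O | intermediate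
24 | 4-methylfuran-2(5H)-one | CC1=CC(=O)OC1 | starting material
25 | trimethyl[(4-methylfuran-2-yl)oxy]silane | Cc1coc(O[Si](C)(C)C)c1 | intermediate
26 | 15-O-trimethylsilyl-6,18-bis-O-(tert-butyldimethylsilyl) derivative of the target | C=C1C[C@H](O[Si](C)(C)C(C)(C)C)[C@H]2[C@](C)(CO[Si](C)(C)C(C)(C)C)CCC[C@]2(C)[C@H]1CC/C(C)=C/[C@H](O[Si](C)(C)C)[C@H]1OC(=O)C=C1C | intermediate
27 | 6,18-bis-O-(tert-butyldimethylsilyl) derivative of the target | C=C1C[C@H](O[Si](C)(C)C(C)(C)C)[C@H]2[C@](C)(CO[Si](C)(C)C(C)(C)C)CCC[C@]2(C)[C@H]1CC/C(C)=C/[C@H](O)[C@H]1OC(=O)C=C1C | intermediate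
28 | CNP0221530.1 | C=C1C[C@H](O)[C@H]2[C@](C)(CO)CCC[C@]2(C)[C@H]1CC/C(C)=C/[C@H](O)[C@H]1OC(=O)C=C1C | target

**Totals**
Total steps: 19. Longest linear sequence: 17 (steps 1–4, 6–16, 18, 19).

**Three steps most likely to fail**

Step 12 (Ti(III) bicyclization). The risks are selectivity at C4 (CH3 versus CH2OTi), early termination after ring A, and isomerisation of the epoxide to an allylic alcohol. The fallback sets out from 15 and comes back at 18, and it replaces the radical cascade by a stereospecific cationic one. Ketone 15 is epoxidised with dimethylsulfoxonium methylide under a chiral La–Li3–tris(binaphthoxide)/Ar3P=O catalyst (hand chosen for the R oxirane) to the single (R)-oxirane epimer F1. SnCl4 in CH2Cl2/MeNO2 at −78 °C with aqueous quench then opens the oxirane at C4 with inversion, closes both rings through the chair–chair cation–olefin pathway and captures the C8 cation with water from the α face, giving 6α-(tert-butyldimethylsilyloxy)-12-chloro-13,14,15,16-tetranorlabdane-8α,18-diol F2. Silylation of the primary alcohol (TBSCl, imidazole) gives the 8α-ol F3, and SOCl2/pyridine at −40 °C dehydrates it toward C17 to give 18.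

Step 18 (late-stage asymmetric vinylogous aldol). The risks are the facial sense and level of induction, and the threo/erythro ratio with the 4-methylfuran. The fallback sets out from 23 and comes back at 27, and it moves stereocontrol from the catalyst to a kinetic resolution. The aldol is run with 25 and BF3·OEt2 (CH2Cl2, −78 °C), which is still threo-selective and gives 27 mixed with its side-chain (R,R) diastereomer F4. Sharpless kinetic resolution (Ti(OiPr)4, L-(+)-DIPT, t-BuOOH, −20 °C) epoxidises the (R)-carbinol isomer to the 13,14-epoxy alcohol F5 and leaves 27, which is separated by chromatography.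

Step 6 (NHK union with the β,γ-unsaturated aldehyde 7). The risks are conjugation or self-condensation of 7. The fallback sets out from 6 and 10 and comes back at 12, and it replaces aldehyde addition by acylation. Alcohol 6 is oxidised (TEMPO, PhI(OAc)2, MeCN/H2O) to (E)-6-chloro-3-methylhex-3-enoic acid F6 and coupled (MeNHOMe·HCl, EDCI) to the Weinreb amide F7. Iodide 10 is lithiated (t-BuLi, Et2O, −78 °C) to (E)-(2-methylhepta-1,6-dien-1-yl)lithium F8, which acylates F7 to give enone 12 directly, bypassing 7 and 11.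

**Further compounds**
F1 | step 12 | tert-butyl{[(6S,3E,7E)-1-chloro-4,8-dimethyl-11-[(2R)-2-methyloxiran-2-yl]undeca-3,7-dien-6-yl]oxy}dimethylsilane | ClCC/C=C(\C)C[C@H](O[Si](C)(C)C(C)(C)C)/C=C(\C)CCC[C@]1(C)CO1
F2 | step 12 | 6α-(tert-butyldimethylsilyloxy)-12-chloro-13,14,15,16-tetranorlabdane-8α,18-diol | C[C@@]1(O)C[C@H](O[Si](C)(C)C(C)(C)C)[C@H]2[C@](C)(CO)CCC[C@]2(C)[C@H]1CCCl
F3 | step 12 | 6α,18-bis(tert-butyldimethylsilyloxy)-12-chloro-13,14,15,16-tetranorlabdan-8α-ol | C[C@@]1(O)C[C@H](O[Si](C)(C)C(C)(C)C)[C@H]2[C@](C)(CO[Si](C)(C)C(C)(C)C)CCC[C@]2(C)[C@H]1CCCl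
F4 | step 18 | side-chain (R,R) diastereomer of 27 | C=C1C[C@H](O[Si](C)(C)C(C)(C)C)[C@H]2[C@](C)(CO[Si](C)(C)C(C)(C)C)CCC[C@]2(C)[C@H]1CC/C(C)=C/[C@@H](O)[C@@H]1OC(=O)C=C1C
F5 | step 18 | 13,14-epoxy alcohol derived from F4 | C=C1C[C@H](O[Si](C)(C)C(C)(C)C)[C@H]2[C@](C)(CO[Si](C)(C)C(C)(C)C)CCC[C@]2(C)[C@H]1CC[C@@]3(C)O[C@@H]3[C@@H](O)[C@@H]4OC(=O)C=C4C
F6 | step 6 | (E)-6-chloro-3-methylhex-3-enoic acid | ClCC/C=C(\C)CC(=O)O
F7 | step 6 | (E)-6-chloro-N-methoxy-N,3-dimethylhex-3-enamide | ClCC/C=C(\C)CC(=O)N(C)OC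
F8 | step 6 | (E)-(2-methylhepta-1,6-dien-1-yl)lithium | [Li]/C=C(\C)CCCC=C
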